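Ring B of the bicyclo[3.3.1]nonane is opened at C7–C1′ and C1–C8. The atoms C6, C7 and C8, with the two methyl groups on C8, then form one prenyl substituent on C5 of an achiral triprenylated aroylphloroglucinol (ring A: C1 to C5 plus C9). In one operation an (E)-geranyl cation adds to C7 of that alkene and the C8 cation is caught by enol carbon C1. This closes ring B, makes both C–C bonds and sets C1, C5 and C7. The precursor is the lupulone-type dienol-one with the 3-(silyloxy)benzoyl group on C3, its enol oxygens capped as trimethylsilyl ethers before the cascade.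

Key step: step 7

**Remarks on the chemistry**

- Numbering: C1–C9 are the bicycle positions of the target and C1′ is the geranyl CH2. In the target the C7 side chain is cis to the C2–C3–C4 bridge (7-endo); the descriptors (1S,5S,7S) refer to the enol tautomer drawn.
- C3 is not strictly blocked: closure there would give the isomeric bridgehead-aroyl skeleton, so C1-over-C3 closure is a selectivity to be secured.
- The three prenyl groups are introduced one per step, so that the slow dearomatising alkylation is run on the purified diprenyl ketone 9.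
- AgX* is the silver salt of one antipode of a confined BINOL-derived imidodiphosphorimidate with an N-triflyl core and 3,3′-aryl walls. Assumption: which antipode gives the (1S,5S,7S) series cannot be predicted and is to be found by screening; the route is written for that antipode.

**Route**

Step 1
Reactants: 1 3-hydroxybenzoic acid
Product: 3 3-(triisopropylsilyloxy)benzoic acid, via triisopropylsilyl 3-(triisopropylsilyloxy)benzoate 2 (not isolated)
Conditions: iPr3SiCl (2.2 equiv), imidazole, DMF, rt; then K2CO3, MeOH/THF/H2O, 0 °C; citric acid to pH 4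
Reagents that add atoms: chlorotriisopropylsilane, CC(C)[Si](Cl)(C(C)C)C(C)C
Why: Silyl chloride/imidazole silylation caps both the phenol and the acid, and the far more labile silyl ester is then hydrolysed selectively while the hindered aryl silyl ether stays.

Step 2
Reactants: 3 3-(triisopropylsilyloxy)benzoic acid
Product: 4 3-(triisopropylsilyloxy)benzoyl chloride
Conditions: (COCl)2, cat. DMF, CH2Cl2, 0 °C → rt; evaporate
Reagents that add atoms: oxalyl chloride, O=C(Cl)C(=O)Cl
Why: Acid chloride formation through the Vilsmeier-type chloroiminium species is mild enough to leave the hindered, acid-tolerant aryl triisopropylsilyl ether untouched.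

Step 3
Reactants: 4 3-(triisopropylsilyloxy)benzoyl chloride; 5 phloroglucinol
Product: 6 (2,4,6-trihydroxyphenyl)[3-(triisopropylsilyloxy)phenyl]methanone
Conditions: AlCl3 (3.5 equiv), CH2Cl2/PhNO2, 0 °C → rt; ice-cold 1 M HCl
Reagents that add atoms: none
Why: Friedel–Crafts C-acylation of the very electron-rich phloroglucinol (three equivalent ring positions) should stop after one acylation because the chelated ketone is deactivated, and the low temperature is chosen to spare the bulky aryl silyl ether.

Step 4
Reactants: 6 (2,4,6-trihydroxyphenyl)[3-(triisopropylsilyloxy)phenyl]methanone; 7 prenyl bromide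
Product: 8 [2,4,6-trihydroxy-3-(3-methylbut-2-en-1-yl)phenyl][3-(triisopropylsilyloxy)phenyl]methanone
Conditions: NaOMe (1.0 equiv), MeOH, −10 °C; 7 (0.9 equiv) added slowly, → 0 °C; pH 5 buffer; recovered 6 recycled
Reagents that add atoms: none
Why: Base-mediated C-alkylation of the acylphloroglucinol anion in a protic solvent (hydrogen bonding to oxygen steers the allylic halide to carbon) should place one prenyl group on either of the two equivalent free ring carbons; the bromide is kept limiting so that mono-alkylation dominates, and the only over-alkylation product to be expected is ketone 9, which step 5 makes anyway.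

Step 5
Reactants: 8 [2,4,6-trihydroxy-3-(3-methylbut-2-en-1-yl)phenyl][3-(triisopropylsilyloxy)phenyl]methanone; 7 prenyl bromide
Product: 9 [2,4,6-trihydroxy-3,5-bis(3-methylbut-2-en-1-yl)phenyl][3-(triisopropylsilyloxy)phenyl]methanone
Conditions: NaOMe (1.05 equiv), MeOH, −10 °C; 7 (1.05 equiv), → 0 °C; pH 5 buffer
Reagents that add atoms: none
Why: The one remaining unsubstituted ring carbon is the most nucleophilic and least hindered carbon of the phenolate, so this second base-mediated C-alkylation should stop at the aromatic 3,5-diprenyl ketone before the slower attack at a substituted carbon sets in.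

Step 6
Reactants: 9 [2,4,6-trihydroxy-3,5-bis(3-methylbut-2-en-1-yl)phenyl][3-(triisopropylsilyloxy)phenyl]methanone; 7 prenyl bromide
Product: 10 3,5-dihydroxy-2,6,6-tris(3-methylbut-2-en-1-yl)-4-[3-(triisopropylsilyloxy)benzoyl]cyclohexa-2,4-dien-1-one (achiral; one tautomer drawn)
Conditions: NaOMe (1.1 equiv), MeOH, −10 °C; 7 (1.1 equiv) added slowly, → 0 °C; pH 5 buffer
Reagents that add atoms: none
Why: Alkylative dearomatisation: with no ring CH left, the phenolate of 9 should be alkylated at one of its two equivalent prenyl-bearing carbons (the acyl-bearing carbon is the least nucleophilic) to give the gem-diprenyl carbon of the lupulone-type dienol-one; no stereocentre arises because that carbon carries two identical groups, and the methoxide is consumed by the acidic substrate so that the aryl silyl ether is spared.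

Step 7
Reactants: 10 3,5-dihydroxy-2,6,6-tris(3-methylbut-2-en-1-yl)-4-[3-(triisopropylsilyloxy)benzoyl]cyclohexa-2,4-dien-1-one; 11 geranyl bromide
Product: 14 (1S,5S,7S)-7-[(2E)-3,7-dimethylocta-2,6-dien-1-yl]-4-hydroxy-8,8-dimethyl-1,5-bis(3-methylbut-2-en-1-yl)-3-[3-(triisopropylsilyloxy)benzoyl]bicyclo[3.3.1]non-3-ene-2,9-dione, via 3,5-bis(trimethylsilyl) dienol ether 12 (not isolated), via 4-O-trimethylsilyl enol ether of the bicycle 13 (not isolated)
Conditions: (Me3Si)2NH (1.5 equiv), cat. Me3SiCl, toluene, 60 °C, evaporate; then AgX* (10 mol %, preformed and dried), Ag2CO3 (0.65 equiv), 4 Å MS, 11 (1.2 equiv, slow addition), CH2Cl2/methylcyclohexane, −60 °C, dark; then pH 7 phosphate buffer/THF, 0 °C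
Reagents that add atoms: none
Why: Proposed new method: soluble AgX* abstracts bromide from 11 to give the (E)-geranyl cation as a contact ion pair with the confined chiral anion, the CH terminus (C7) of one C5 prenyl alkene attacks its primary end in the Markovnikov sense (C7–C1′), and the C8 tertiary cation is captured by the C1=C2 silyl enol ether (C1–C8) with transfer of Me3Si+ to the anion, which insoluble Ag2CO3 converts back into AgX*, so that no protic acid is released. The closest known reaction types are silver halide abstraction under chiral-anion phase transfer, confined-acid cation–olefin cyclisations of terpenes, silyl enol ether-terminated polyene cyclisations and the acid-mediated closure of dearomatised prenylated acylphloroglucinols to bicyclo[3.3.1]nonanetriones. Ring B closes in a 6-(enolexo) mode, the nucleophilic C1=C2 bond lying outside the new ring and C8 being the cationic terminus, through a boat-like arrangement that keeps the C7 side chain off ring A. C5 and C1 are fixed together by which of the two enantiotopic C5 prenyl groups reacts, since the C9 bridge can only span one face of ring A, and C7 by the alkene face that meets the cation; both are decided by the confined anion and not by the flat substrate, and facial control alone should already give enantioenriched 7-endo and 7-exo diastereomers that can be separated. The step needs alkene-over-enol attack, C1-over-C3 and C-over-O closure and retention of the E alkene: the silyl caps remove the acidic O–H groups and shield the oxygens, O-closure would give a tertiary alkyl vinylogous ester that can re-ionise whereas C–C closure is irreversible, C3 is the more hindered and less nucleophilic carbon because the aroyl group sits on it, C5 is quaternary, and −60 °C in a weakly polar medium should prevent isomerisation of the allyl cation.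

Step 8
Reactants: 14 (1S,5S,7S)-7-[(2E)-3,7-dimethylocta-2,6-dien-1-yl]-4-hydroxy-8,8-dimethyl-1,5-bis(3-methylbut-2-en-1-yl)-3-[3-(triisopropylsilyloxy)benzoyl]bicyclo[3.3.1]non-3-ene-2,9-dione
Product: 15 (1S,5S,7S)-7-[(2E)-3,7-dimethylocta-2,6-dien-1-yl]-4-hydroxy-3-(3-hydroxybenzoyl)-8,8-dimethyl-1,5-bis(3-methylbut-2-en-1-yl)bicyclo[3.3.1]non-3-ene-2,9-dione
Conditions: Bu4NF (1.1 equiv), AcOH (1.1 equiv), THF, 0 °C; dilute citric acid wash
Reagents that add atoms: none
Why: Fluoride-mediated desilylation cleaves the aryl Si–O bond under buffered, near-neutral conditions that should leave the enolised triketone, the four trisubstituted alkenes and the three stereocentres (two quaternary bridgeheads and a C7 with no adjacent carbonyl) unchanged.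

**Compound list**

1 | 3-hydroxybenzoic acid | O=C(O)c1cccc(O)c1 | starting material
2 | triisopropylsilyl 3-(triisopropylsilyloxy)benzoate | CC(C)[Si](C(C)C)(C(C)C)OC(=O)c1cccc(O[Si](C(C)C)(C(C)C)C(C)C)c1 | intermediate
3 | 3-(triisopropylsilyloxy)benzoic acid | O=C(O)c1cccc(O[Si](C(C)C)(C(C)C)C(C)C)c1 | intermediate
4 | 3-(triisopropylsilyloxy)benzoyl chloride | O=C(Cl)c1cccc(O[Si](C(C)C)(C(C)C)C(C)C)c1 | intermediate
5 | phloroglucinol (benzene-1,3,5-triol) | Oc1cc(O)cc(O)c1 | starting material
6 | (2,4,6-trihydroxyphenyl)[3-(triisopropylsilyloxy)phenyl]methanone | O=C(c1cccc(O[Si](C(C)C)(C(C)C)C(C)C)c1)c1c(O)cc(O)cc1O | intermediate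
7 | prenyl bromide (1-bromo-3-methylbut-2-ene) | CC(C)=CCBr | starting material
8 | [2,4,6-trihydroxy-3-(3-methylbut-2-en-1-yl)phenyl][3-(triisopropylsilyloxy)phenyl]methanone | O=C(c1cccc(O[Si](C(C)C)(C(C)C)C(C)C)c1)c1c(O)cc(O)c(CC=C(C)C)c1O | intermediate
9 | [2,4,6-trihydroxy-3,5-bis(3-methylbut-2-en-1-yl)phenyl][3-(triisopropylsilyloxy)phenyl]methanone | O=C(c1cccc(O[Si](C(C)C)(C(C)C)C(C)C)c1)c1c(O)c(CC=C(C)C)c(O)c(CC=C(C)C)c1O | intermediate
10 | 3,5-dihydroxy-2,6,6-tris(3-methylbut-2-en-1-yl)-4-[3-(triisopropylsilyloxy)benzoyl]cyclohexa-2,4-dien-1-one (achiral key-step precursor) | O=C1C(CC=C(C)C)=C(O)C(C(=O)c2cccc(O[Si](C(C)C)(C(C)C)C(C)C)c2)=C(O)C1(CC=C(C)C)CC=C(C)C | intermediate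
11 | geranyl bromide ((2E)-1-bromo-3,7-dimethylocta-2,6-diene) | CC(C)=CCC/C(C)=C/CBr | starting material
12 | 2,6,6-tris(3-methylbut-2-en-1-yl)-4-[3-(triisopropylsilyloxy)benzoyl]-3,5-bis(trimethylsilyloxy)cyclohexa-2,4-dien-1-one (achiral; one silyl tautomer drawn) | O=C1C(CC=C(C)C)=C(O[Si](C)(C)C)C(C(=O)c2cccc(O[Si](C(C)C)(C(C)C)C(C)C)c2)=C(O[Si](C)(C)C)C1(CC=C(C)C)CC=C(C)C | intermediate
13 | (1S,5S,7S)-7-[(2E)-3,7-dimethylocta-2,6-dien-1-yl]-8,8-dimethyl-1,5-bis(3-methylbut-2-en-1-yl)-3-[3-(triisopropylsilyloxy)benzoyl]-4-(trimethylsilyloxy)bicyclo[3.3.1]non-3-ene-2,9-dione | CC(C)=CCC/C(C)=C/C[C@H]1C[C@]2(CC=C(C)C)C(=O)[C@@](CC=C(C)C)(C(=O)C(C(=O)c3cccc(O[Si](C(C)C)(C(C)C)C(C)C)c3)=C2O[Si](C)(C)C)C1(C)C | intermediate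
14 | (1S,5S,7S)-7-[(2E)-3,7-dimethylocta-2,6-dien-1-yl]-4-hydroxy-8,8-dimethyl-1,5-bis(3-methylbut-2-en-1-yl)-3-[3-(triisopropylsilyloxy)benzoyl]bicyclo[3.3.1]non-3-ene-2,9-dione (C7 side chain cis to the C2–C3–C4 bridge) | CC(C)=CCC/C(C)=C/C[C@H]1C[C@]2(CC=C(C)C)C(=O)[C@@](CC=C(C)C)(C(=O)C(C(=O)c3cccc(O[Si](C(C)C)(C(C)C)C(C)C)c3)=C2O)C1(C)C | intermediate
15 | (1S,5S,7S)-7-[(2E)-3,7-dimethylocta-2,6-dien-1-yl]-4-hydroxy-3-(3-hydroxybenzoyl)-8,8-dimethyl-1,5-bis(3-methylbut-2-en-1-yl)bicyclo[3.3.1]non-3-ene-2,9-dione (CNP0290731.1) | CC(C)=CCC/C(C)=C/C[C@H]1C[C@]2(CC=C(C)C)C(=O)[C@@](CC=C(C)C)(C(=O)C(C(=O)c3cccc(O)c3)=C2O)C1(C)C | target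

**Step count**

Total step count: 8. Longest linear sequence: 8 steps (1 → 3 → 4 → 6 → 8 → 9 → 10 → 14 → 15).

**Steps most likely to fail**

1. Step 7 (proposed new method).
What may go wrong: the geranyl cation may be intercepted by a silyl enol ether carbon or oxygen (direct Mukaiyama-type geranylation), by the C1 prenyl alkene or by further 11. The C8 cation may close on oxygen or on C3, or lose a proton to an isopropenyl group. Selection of prenyl group and alkene face may be weak, and the boat-like closure needed for the 7-endo series may be slow.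
Fallback (known chemistry; the C7 stereocentre is made first in the side chain and ring B is closed in a separate acid step): it sets out from 9 and comes back at 14. (R)-4-Benzyloxazolidin-2-one is N-acylated (n-BuLi, 3-methylbut-2-enoyl chloride, THF, −78 °C) to (R)-4-benzyl-3-(3-methylbut-2-enoyl)oxazolidin-2-one F1. Its sodium dienolate (NaN(SiMe3)2, THF, −78 °C) is alkylated at the α-carbon by 11, anti to the benzyl group (deconjugative Evans alkylation), to give (R)-4-benzyl-3-[(2R,4E)-5,9-dimethyl-2-(prop-1-en-2-yl)deca-4,8-dienoyl]oxazolidin-2-one F2. LiBH4 (Et2O, 1 equiv H2O, 0 °C) releases (2R,4E)-5,9-dimethyl-2-(prop-1-en-2-yl)deca-4,8-dien-1-ol F3, and Tf2O/2,6-lutidine (CH2Cl2, −78 °C) converts it into (2R,4E)-5,9-dimethyl-2-(prop-1-en-2-yl)deca-4,8-dien-1-yl trifluoromethanesulfonate F4, used at once. Alkylative dearomatisation of 9 with F4 (LiN(SiMe3)2, THF, −40 °C) at a prenyl-bearing ring carbon should give 3,5-dihydroxy-6-[(2S,4E)-5,9-dimethyl-2-(prop-1-en-2-yl)deca-4,8-dien-1-yl]-2,6-bis(3-methylbut-2-en-1-yl)-4-[3-(triisopropylsilyloxy)benzoyl]cyclohexa-2,4-dien-1-one F5 as both epimers at the new quaternary carbon. Formic acid (rt, short contact) protonates the isopropenyl group and the C8 cation closes on C1, a cationic cyclisation known for this substrate class. The epimer with the matching quaternary centre should give 14; the other epimer is expected to lead to the 7-exo diastereomer, which is removed by chromatography.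

2. Step 6.
What may go wrong: the third alkylation may take place on oxygen instead of carbon, may run on to a tetraprenyl product, or may be too slow at a temperature that spares the silyl ether from the alkoxide.
Fallback (transition-metal allylation in place of halide/alkoxide alkylation): it sets out from 9 and comes back at 10, and no new compound is made on the way (F0). 9 is treated with tert-butyl prenyl carbonate (1.2 equiv) and Pd(PPh3)4 (5 mol %, zerovalent palladium) in THF at rt (Tsuji–Trost C-prenylation). Any O-prenyl ether is re-ionised by the catalyst and should funnel to the C-prenylated, dearomatised dienol-one, and no alkoxide builds up to threaten the silyl ether.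

3. Step 3.
What may go wrong: AlCl3/HCl may strip the silyl ether, and O-acylation or a second acylation may compete.
Fallback (aryllithium acylation in place of electrophilic substitution): it sets out from 5 and 4 and comes back at 6. 5 is converted (MeOCH2Cl, iPr2NEt, CH2Cl2) into 1,3,5-tris(methoxymethoxy)benzene F6. Lithiation between two acetal oxygens (n-BuLi, THF, 0 °C) and addition of the aryllithium to 4 at −78 °C should give [2,4,6-tris(methoxymethoxy)phenyl][3-(triisopropylsilyloxy)phenyl]methanone F7. Catalytic HCl in MeOH (40 °C) removes the three acetals while the aryl triisopropylsilyl ether tolerates dilute acid, giving 6.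

**Further compounds**

F1 | step 7 | (R)-4-benzyl-3-(3-methylbut-2-enoyl)oxazolidin-2-one | CC(C)=CC(=O)N1[C@H](Cc2ccccc2)COC1=O
F2 | step 7 | (R)-4-benzyl-3-[(2R,4E)-5,9-dimethyl-2-(prop-1-en-2-yl)deca-4,8-dienoyl]oxazolidin-2-one | C=C(C)[C@@H](C/C=C(\C)CCC=C(C)C)C(=O)N1[C@H](Cc2ccccc2)COC1=O
F3 | step 7 | (2R,4E)-5,9-dimethyl-2-(prop-1-en-2-yl)deca-4,8-dien-1-ol | OC[C@@H](C(C)=C)C/C=C(\C)CCC=C(C)C
F4 | step 7 | (2R,4E)-5,9-dimethyl-2-(prop-1-en-2-yl)deca-4,8-dien-1-yl trifluoromethanesulfonate | O=S(=O)(OC[C@@H](C(C)=C)C/C=C(\C)CCC=C(C)C)C(F)(F)F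
F5 | step 7 | 3,5-dihydroxy-6-[(2S,4E)-5,9-dimethyl-2-(prop-1-en-2-yl)deca-4,8-dien-1-yl]-2,6-bis(3-methylbut-2-en-1-yl)-4-[3-(triisopropylsilyloxy)benzoyl]cyclohexa-2,4-dien-1-one (both epimers at the ring quaternary carbon) | O=C1C(CC=C(C)C)=C(O)C(C(=O)c2cccc(O[Si](C(C)C)(C(C)C)C(C)C)c2)=C(O)C1(CC=C(C)C)C[C@@H](C(C)=C)C/C=C(\C)CCC=C(C)C
F0 | step 6 | none | none
F6 | step 3 | 1,3,5-tris(methoxymethoxy)benzene | COCOc1cc(OCOC)cc(OCOC)c1
F7 | step 3 | [2,4,6-tris(methoxymethoxy)phenyl][3-(triisopropylsilyloxy)phenyl]methanone | COCOc1cc(OCOC)c(C(=O)c2cccc(O[Si](C(C)C)(C(C)C)C(C)C)c2)c(OCOC)c1
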